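The target ring, if C4 is imagined as a carbonyl carbon, becomes a cyclohex-2-enone carrying prenyl at its C5 and methyl at its C6. Target C2 (prenyl) then maps onto the β-carbon of an enal and C3 (methyl) onto the nucleophilic α-carbon of an acetoacetate. One operation, an amine-catalysed Michael addition followed by acid-induced decarboxylative aldol condensation, forms C2–C3 and C5–C6, closes the ring and sets C2 (and, by equilibration, C3). Its precursors are (E)-6-methylhepta-2,5-dienal and tert-butyl 2-methyl-3-oxobutanoate. The enone then receives phenyl at C6, a formyl equivalent at C1 and the C3=C4 alkene; the aroyl group comes from an aryllithium.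

Key step: step 4

Assumption: the iminium ion is taken to react on the face away from the diphenyl(silyloxy)methyl group, which calls for the (R)-catalyst; the target is (1S,2S,6S), with the C1 group trans to both neighbours.
Remark: ring atoms are numbered as in the target throughout (C1 aroyl, C2 prenyl, C3 methyl, C4 =CH, C5 CH2, C6 phenyl).
Remark: phenyl is placed on sp2 C6 and hydrogen is added last, because a phenyl nucleophile adding to the enone would enter axially, trans to the C2 prenyl group, which is the wrong C6 configuration.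

Step 1
Reactants: 1 prop-2-yn-1-ol (propargyl alcohol); 2 1-bromo-3-methylbut-2-ene (prenyl bromide)
Product: 3 6-methylhept-5-en-2-yn-1-ol
Conditions: CuI (10 mol%), K2CO3, nBu4NBr (cat.), DMF, rt
Reagents that add atoms: none
Why: The copper acetylide formed in situ should displace the primary allylic bromide at its unhindered terminus (copper-catalysed alkyne allylation), giving the skipped enyne without protection of the hydroxyl.

Step 2
Reactants: 3 6-methylhept-5-en-2-yn-1-ol
Product: 4 (2E)-6-methylhepta-2,5-dien-1-ol
Conditions: NaAlH2(OCH2CH2OMe)2, THF, 0 °C to rt; aqueous Rochelle salt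
Reagents that add atoms: none
Why: Hydroxyl-directed trans-hydroalumination of the propargylic alcohol and protonolysis should give the (E)-allylic alcohol only, the isolated trisubstituted alkene being inert to the aluminium hydride.

Step 3
Reactants: 4 (2E)-6-methylhepta-2,5-dien-1-ol
Product: 5 (2E)-6-methylhepta-2,5-dienal
Conditions: MnO2, CH2Cl2, rt
Reagents that add atoms: none
Why: MnO2 oxidises the allylic alcohol selectively under neutral conditions, which avoids acid- or base-induced migration of the prenyl double bond into conjugation.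

Step 4
Reactants: 5 (2E)-6-methylhepta-2,5-dienal; 6 tert-butyl 2-methyl-3-oxobutanoate
Product: 9 (5R,6R)-6-methyl-5-(3-methylbut-2-en-1-yl)cyclohex-2-en-1-one, via Michael adduct 7 (not isolated), via keto aldehyde 8 (not isolated)
Conditions: (R)-2-[diphenyl(trimethylsilyloxy)methyl]pyrrolidine (20 mol%), PhCO2H (20 mol%), toluene, 0 °C, slow addition of 5 to 6 (1.5 equiv); then TsOH·H2O (50 mol%), 80 °C
Reagents that add atoms: none
Why: The enal and the secondary amine give an (E)-iminium ion in which the diphenyl(silyloxy)methyl group covers one face, the enol of 6 adds through its central carbon to the β-carbon from the open face, and after hydrolysis TsOH cleaves the tert-butyl ester so that the β-keto acid loses CO2 and the methyl ketone condenses with the aldehyde. The closest known reaction type is the diarylprolinol silyl ether-catalysed Michael addition of β-keto esters to enals followed by acid-induced decarboxylation and aldol condensation to 5-substituted cyclohex-2-enones. The ring closes by a 6-(enolendo)-exo-trig aldol addition of the methyl ketone enol to the aldehyde carbon, followed by loss of water. C2 is set by the catalyst (the (R)-enantiomer delivers the nucleophile to the face required for the target), whereas C3 is set thermodynamically, the α-methyl ketone equilibrating to the trans arrangement in which methyl and prenyl are both equatorial. The step needs 1,4-addition to be faster than deprotonation of the iminium ion at the doubly allylic CH2 of the enal (which would move the prenyl double bond into conjugation), hence the acid buffer, the low temperature and the excess of keto ester; the direction of the aldol step is secured by the substrate, because only the methyl group of the ketone can reach the aldehyde through a six-membered transition state.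

Step 5
Reactants: 9 (5R,6R)-6-methyl-5-(3-methylbut-2-en-1-yl)cyclohex-2-en-1-one
Product: 11 (5S,6R)-6-methyl-5-(3-methylbut-2-en-1-yl)-3-phenylcyclohex-2-en-1-one, via silyl enol ether 10 (not isolated)
Conditions: PhMgBr, CuBr·SMe2 (10 mol%), Me3SiCl, THF, −78 °C; then Pd(OAc)2 (1.1 equiv), MeCN, rt
Reagents that add atoms: phenylmagnesium bromide, Br[Mg]c1ccccc1; chlorotrimethylsilane, C[Si](C)(C)Cl (silyl group in 10 only)
Why: Copper-catalysed 1,4-addition of the Grignard reagent with in situ silylation gives a regiodefined silyl enol ether, and Saegusa–Ito dehydrogenation restores the enone so that phenyl sits on sp2 C6 and the configuration created in the addition is erased.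

Step 6
Reactants: 11 (5S,6R)-6-methyl-5-(3-methylbut-2-en-1-yl)-3-phenylcyclohex-2-en-1-one
Product: 13 trimethyl{[(5S,6R)-6-methyl-5-(3-methylbut-2-en-1-yl)-3-phenylcyclohexa-1,3-dien-1-yl]oxy}silane, via potassium dienolate 12 (not isolated)
Conditions: KN(SiMe3)2 (0.95 equiv), THF, −78 to 0 °C; then Me3SiCl, −78 °C
Reagents that add atoms: chlorotrimethylsilane, C[Si](C)(C)Cl; potassium bis(trimethylsilyl)amide, C[Si](C)(C)[N-][Si](C)(C)C.[K+] (potassium in 12 only)
Why: With a slight deficit of base the enolates equilibrate to the through-conjugated dienolate formed by loss of a C1 proton, the thermodynamic enolate of a β-substituted cyclohexenone, and O-silylation fixes it as the linear dienol ether.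

Step 7
Reactants: 13 trimethyl{[(5S,6R)-6-methyl-5-(3-methylbut-2-en-1-yl)-3-phenylcyclohexa-1,3-dien-1-yl]oxy}silane
Product: 14 (4S,5S,6R)-4-(dimethoxymethyl)-6-methyl-5-(3-methylbut-2-en-1-yl)-3-phenylcyclohex-2-en-1-one
Conditions: HC(OMe)3, Me3SiOTf (10 mol%), CH2Cl2, −78 °C
Reagents that add atoms: trimethyl orthoformate, COC(OC)OC
Why: In a vinylogous Mukaiyama reaction the dimethoxycarbenium ion should attack the γ-terminus C1 of the dienol ether anti to the adjacent prenyl group, returning the conjugated enone with a masked formyl group at C1 trans to prenyl.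

Step 8
Reactants: 14 (4S,5S,6R)-4-(dimethoxymethyl)-6-methyl-5-(3-methylbut-2-en-1-yl)-3-phenylcyclohex-2-en-1-one
Product: 16 (2R,3S,4S,5S)-4-(dimethoxymethyl)-2-methyl-3-(3-methylbut-2-en-1-yl)-5-phenylcyclohexan-1-one, via lithium enolate 15 (not isolated)
Conditions: Li (2.2 equiv), NH3(l), THF, tBuOH (1 equiv), −78 °C; then NH4Cl
Reagents that add atoms: lithium, [Li] (in 15 only)
Why: Dissolving-metal reduction of the enone protonates the benzylic β-carbon C6 axially in the all-equatorial half-chair, so hydrogen enters trans to the C2 prenyl group and phenyl ends equatorial, cis to prenyl and trans to the C1 substituent, while the isolated alkene and the acetal are untouched.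

Step 9
Reactants: 16 (2R,3S,4S,5S)-4-(dimethoxymethyl)-2-methyl-3-(3-methylbut-2-en-1-yl)-5-phenylcyclohexan-1-one
Product: 18 (3S,4R,5S)-4-(dimethoxymethyl)-2-methyl-3-(3-methylbut-2-en-1-yl)-5-phenylcyclohex-1-en-1-yl trifluoromethanesulfonate, via magnesium enolate 17 (not isolated)
Conditions: iPr2NMgBr (1.2 equiv), Et2O–THF, rt, 12 h; then N-(5-chloropyridin-2-yl)-1,1,1-trifluoro-N-(trifluoromethylsulfonyl)methanesulfonamide, 0 °C to rt
Reagents that add atoms: N-(5-chloropyridin-2-yl)-1,1,1-trifluoro-N-(trifluoromethylsulfonyl)methanesulfonamide, O=S(=O)(N(c1ccc(Cl)cn1)S(=O)(=O)C(F)(F)F)C(F)(F)F; bromomagnesium diisopropylamide, CC(C)N([Mg]Br)C(C)C (MgBr in 17 only)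
Why: Reversible deprotonation by the magnesium amide equilibrates the enolates toward the more substituted C3=C4 isomer, which O-sulfonylation by the N-pyridyl triflimide traps as the enol triflate (thermodynamic enolate trapping).

Step 10
Reactants: 18 (3S,4R,5S)-4-(dimethoxymethyl)-2-methyl-3-(3-methylbut-2-en-1-yl)-5-phenylcyclohex-1-en-1-yl trifluoromethanesulfonate
Product: 20 (1S,2S,6S)-3-methyl-2-(3-methylbut-2-en-1-yl)-6-phenylcyclohex-3-ene-1-carbaldehyde, via alkene acetal 19 (not isolated)
Conditions: Pd(OAc)2 (5 mol%), PPh3 (10 mol%), HCO2H, nBu3N, DMF, 60 °C; then 2 M HCl, THF, rt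
Reagents that add atoms: water, O
Why: Palladium-catalysed formate reduction replaces the triflate by hydrogen without moving the C3=C4 bond, and mild aqueous acid then unmasks the aldehyde, whose C1 centre is the thermodynamically preferred all-equatorial epimer (any cis isomer should equilibrate on brief treatment with K2CO3 in MeOH).

Step 11
Reactants: 21 5-hydroxy-3,4-dimethoxybenzaldehyde
Product: 23 4,5-dimethoxybenzene-1,3-diol, via aryl formate 22 (not isolated)
Conditions: H2O2 (30% aq.), H2SO4 (cat.), MeOH, rt
Reagents that add atoms: hydrogen peroxide, OO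
Why: In this acid-catalysed Dakin oxidation the electron-rich aryl group (methoxy para to the formyl group) migrates in the peroxide adduct to give the formate, which methanol cleaves to the phenol.

Step 12
Reactants: 23 4,5-dimethoxybenzene-1,3-diol
Product: 24 1,2-dimethoxy-3,5-bis(methoxymethoxy)benzene
Conditions: MeOCH2Cl, iPr2NEt, CH2Cl2, 0 °C to rt
Reagents that add atoms: chloromethyl methyl ether, COCCl
Why: O-Alkylation of both phenols gives MOM ethers, which act as strong ortho-directing groups in the next step and come off under mild acid at the end.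

Step 13
Reactants: 24 1,2-dimethoxy-3,5-bis(methoxymethoxy)benzene; 20 (1S,2S,6S)-3-methyl-2-(3-methylbut-2-en-1-yl)-6-phenylcyclohex-3-ene-1-carbaldehyde
Product: 26 [3,4-dimethoxy-2,6-bis(methoxymethoxy)phenyl][(1S,2S,6S)-3-methyl-2-(3-methylbut-2-en-1-yl)-6-phenylcyclohex-3-en-1-yl]methanol (both carbinol epimers), via aryllithium 25 (not isolated)
Conditions: 24 (1.5 equiv), nBuLi, THF, 0 °C; then 20, −78 °C
Reagents that add atoms: n-butyllithium, [Li]CCCC (lithium in 25 only)
Why: Directed ortho-lithiation should take place at the arene position flanked by the two chelating MOM ethers, and the aryllithium adds to the aldehyde to give a carbinol whose new centre is removed in the next step.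

Step 14
Reactants: 26 the carbinol from step 13
Product: 27 [3,4-dimethoxy-2,6-bis(methoxymethoxy)phenyl][(1S,2S,6S)-3-methyl-2-(3-methylbut-2-en-1-yl)-6-phenylcyclohex-3-en-1-yl]methanone
Conditions: Dess–Martin periodinane, CH2Cl2, rt
Reagents that add atoms: none
Why: Dess–Martin oxidation converts the hindered benzylic alcohol to the aryl ketone under near-neutral conditions that spare the MOM ethers and both alkenes and leave C1 in its stable trans,trans arrangement.

Step 15
Reactants: 27 the bis-MOM ketone from step 14
Product: 28 (2,6-dihydroxy-3,4-dimethoxyphenyl)[(1S,2S,6S)-3-methyl-2-(3-methylbut-2-en-1-yl)-6-phenylcyclohex-3-en-1-yl]methanone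
Conditions: HCl (3 M in MeOH), rt
Reagents that add atoms: none
Why: Acid-catalysed transacetalisation with methanol removes both MOM groups, which flank the ketone and cleave readily, under conditions mild enough for the two trisubstituted alkenes.

Compound list
1 | prop-2-yn-1-ol | C#CCO | starting material
2 | 1-bromo-3-methylbut-2-ene | CC(C)=CCBr | starting material
3 | 6-methylhept-5-en-2-yn-1-ol | OCC#CCC=C(C)C | intermediate
4 | (2E)-6-methylhepta-2,5-dien-1-ol | OC/C=C/CC=C(C)C | intermediate
5 | (2E)-6-methylhepta-2,5-dienal | O=C/C=C/CC=C(C)C | intermediate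
6 | tert-butyl 2-methyl-3-oxobutanoate (racemic) | CC(=O)C(C)C(=O)OC(C)(C)C | starting material
7 | tert-butyl (3S)-2-acetyl-2,6-dimethyl-3-(2-oxoethyl)hept-5-enoate (both C2 epimers) | O=CC[C@H](CC=C(C)C)C(C)(C(C)=O)C(=O)OC(C)(C)C | intermediate (not isolated)
8 | (3S)-4-methyl-3-(3-methylbut-2-en-1-yl)-5-oxohexanal (both C4 epimers) | O=CC[C@H](CC=C(C)C)C(C)C(C)=O | intermediate (not isolated)
9 | (5R,6R)-6-methyl-5-(3-methylbut-2-en-1-yl)cyclohex-2-en-1-one (methyl and prenyl trans) | C1[C@H](CC=C(C)C)[C@@H](C)C(=O)C=C1 | intermediate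
10 | trimethyl{[(3S,5S,6R)-6-methyl-5-(3-methylbut-2-en-1-yl)-3-phenylcyclohex-1-en-1-yl]oxy}silane (phenyl expected trans to prenyl; this centre is erased in the same step) | C1[C@H](CC=C(C)C)[C@@H](C)C(O[Si](C)(C)C)=C[C@H]1c1ccccc1 | intermediate (not isolated)
11 | (5S,6R)-6-methyl-5-(3-methylbut-2-en-1-yl)-3-phenylcyclohex-2-en-1-one | C1[C@H](CC=C(C)C)[C@@H](C)C(=O)C=C1c1ccccc1 | intermediate
12 | potassium (5S,6R)-6-methyl-5-(3-methylbut-2-en-1-yl)-3-phenylcyclohexa-1,3-dien-1-olate | [K+].[O-]C1=CC(c2ccccc2)=C[C@H](CC=C(C)C)[C@H]1C | intermediate (not isolated)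
13 | trimethyl{[(5S,6R)-6-methyl-5-(3-methylbut-2-en-1-yl)-3-phenylcyclohexa-1,3-dien-1-yl]oxy}silane | C[Si](C)(C)OC1=CC(c2ccccc2)=C[C@H](CC=C(C)C)[C@H]1C | intermediate
14 | (4S,5S,6R)-4-(dimethoxymethyl)-6-methyl-5-(3-methylbut-2-en-1-yl)-3-phenylcyclohex-2-en-1-one | COC(OC)[C@H]1[C@H](CC=C(C)C)[C@@H](C)C(=O)C=C1c1ccccc1 | intermediate
15 | lithium enolate of 16 with the enolate double bond toward the ring CH2 (C4=C5 in target numbering; ring centres as in 16) | COC(OC)[C@H]1[C@H](CC=C(C)C)[C@@H](C)C([O-])=C[C@@H]1c1ccccc1.[Li+] | intermediate (not isolated)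
16 | (2R,3S,4S,5S)-4-(dimethoxymethyl)-2-methyl-3-(3-methylbut-2-en-1-yl)-5-phenylcyclohexan-1-one (all ring substituents equatorial) | COC(OC)[C@H]1[C@H](CC=C(C)C)[C@@H](C)C(=O)C[C@@H]1c1ccccc1 | intermediate
17 | bromomagnesium enolate of 16 with the enolate double bond toward the methyl-bearing carbon (C3=C4 in target numbering) | COC(OC)[C@H]1[C@H](CC=C(C)C)C(C)=C(O[Mg]Br)C[C@@H]1c1ccccc1 | intermediate (not isolated)
18 | (3S,4R,5S)-4-(dimethoxymethyl)-2-methyl-3-(3-methylbut-2-en-1-yl)-5-phenylcyclohex-1-en-1-yl trifluoromethanesulfonate | COC(OC)[C@H]1[C@H](CC=C(C)C)C(C)=C(OS(=O)(=O)C(F)(F)F)C[C@@H]1c1ccccc1 | intermediate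
19 | [(1S,5S,6S)-6-(dimethoxymethyl)-4-methyl-5-(3-methylbut-2-en-1-yl)cyclohex-3-en-1-yl]benzene | COC(OC)[C@H]1[C@H](CC=C(C)C)C(C)=CC[C@@H]1c1ccccc1 | intermediate (not isolated)
20 | (1S,2S,6S)-3-methyl-2-(3-methylbut-2-en-1-yl)-6-phenylcyclohex-3-ene-1-carbaldehyde | O=C[C@H]1[C@H](CC=C(C)C)C(C)=CC[C@@H]1c1ccccc1 | intermediate
21 | 5-hydroxy-3,4-dimethoxybenzaldehyde | COc1cc(C=O)cc(O)c1OC | starting material
22 | 3-hydroxy-4,5-dimethoxyphenyl formate | COc1cc(OC=O)cc(O)c1OC | intermediate (not isolated)
23 | 4,5-dimethoxybenzene-1,3-diol | COc1cc(O)cc(O)c1OC | intermediate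
24 | 1,2-dimethoxy-3,5-bis(methoxymethoxy)benzene | COc1cc(OCOC)cc(OCOC)c1OC | intermediate
25 | [3,4-dimethoxy-2,6-bis(methoxymethoxy)phenyl]lithium | COc1cc(OCOC)c([Li])c(OCOC)c1OC | intermediate (not isolated)
26 | [3,4-dimethoxy-2,6-bis(methoxymethoxy)phenyl][(1S,2S,6S)-3-methyl-2-(3-methylbut-2-en-1-yl)-6-phenylcyclohex-3-en-1-yl]methanol (both carbinol epimers) | COc1cc(OCOC)c(C(O)[C@H]2[C@H](CC=C(C)C)C(C)=CC[C@@H]2c2ccccc2)c(OCOC)c1OC | intermediate
27 | [3,4-dimethoxy-2,6-bis(methoxymethoxy)phenyl][(1S,2S,6S)-3-methyl-2-(3-methylbut-2-en-1-yl)-6-phenylcyclohex-3-en-1-yl]methanone | COc1cc(OCOC)c(C(=O)[C@H]2[C@H](CC=C(C)C)C(C)=CC[C@@H]2c2ccccc2)c(OCOC)c1OC | intermediate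
28 | (2,6-dihydroxy-3,4-dimethoxyphenyl)[(1S,2S,6S)-3-methyl-2-(3-methylbut-2-en-1-yl)-6-phenylcyclohex-3-en-1-yl]methanone | COc1cc(O)c(C(=O)[C@H]2[C@H](CC=C(C)C)C(C)=CC[C@@H]2c2ccccc2)c(O)c1OC | target

Total step count: 15. Longest linear sequence: 13 steps (steps 1 to 10, then 13 to 15); the aryl fragment (steps 11 and 12) is made in parallel.

Steps most likely to fail

Step 4. The α-branched keto ester may add too slowly. The amine could then deprotonate the iminium ion at the doubly allylic CH2, moving the prenyl double bond into conjugation, or the enal could condense with itself. Acid could also attack the prenyl alkene during the TsOH stage. The fallback sets out from 5 and uses the faster, unsubstituted nucleophile tert-butyl 3-oxobutanoate under the same iminium catalysis, leaving the methyl group for later. It should give tert-butyl (3S)-2-acetyl-6-methyl-3-(2-oxoethyl)hept-5-enoate F1, which on TsOH treatment passes through (3S)-3-(3-methylbut-2-en-1-yl)-5-oxohexanal F2 to (5R)-5-(3-methylbut-2-en-1-yl)cyclohex-2-en-1-one F3. Kinetic deprotonation at the α′ carbon with LiN(iPr)2 at −78 °C gives lithium (3R)-3-(3-methylbut-2-en-1-yl)cyclohexa-1,5-dien-1-olate F4, and methylation with MeI anti to the prenyl group returns to the route at 9.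

Step 9. Equilibration of the magnesium enolates may stop short and leave the less substituted isomer, or O-sulfonylation of the magnesium enolate may be slow. The fallback sets out from 16 through enolate 17 and moves the regiochemical control to an isolable silyl enol ether. Silylation of 17 (Me3SiCl, Et3N, DMPU) should give trimethyl{[(3S,4R,5S)-4-(dimethoxymethyl)-2-methyl-3-(3-methylbut-2-en-1-yl)-5-phenylcyclohex-1-en-1-yl]oxy}silane F5, which can be freed from its regioisomer. MeLi then releases the regiodefined lithium (3S,4R,5S)-4-(dimethoxymethyl)-2-methyl-3-(3-methylbut-2-en-1-yl)-5-phenylcyclohex-1-en-1-olate F6, and PhNTf2 converts it to the triflate, rejoining the route at 18.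

Step 13. Deprotonation of 24 may also occur at the other doubly flanked position (between a MOM ether and a methoxy group), and the aryllithium may abstract the α-proton of the branched aldehyde instead of adding. The fallback sets out from 21 and makes the aryl anion by bromine–lithium exchange from a bromide placed before the Dakin step. Bromination of 21 (Br2, AcOH) ortho to the free hydroxyl, between OH and CHO as with 3-hydroxy-4-methoxybenzaldehyde, should give 2-bromo-3-hydroxy-4,5-dimethoxybenzaldehyde F7. Dakin oxidation (H2O2, cat. H2SO4, MeOH) through 2-bromo-3-hydroxy-4,5-dimethoxyphenyl formate F8 should give 2-bromo-4,5-dimethoxybenzene-1,3-diol F9. Protection with MeOCH2Cl and iPr2NEt gives 2-bromo-4,5-dimethoxy-1,3-bis(methoxymethoxy)benzene F10. Exchange with nBuLi at −78 °C then gives aryllithium 25 at one position only; transmetalation of 25 with CeCl3 before adding 20 suppresses proton transfer, and the route continues to 26.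

Further compounds
F1 | step 4 | tert-butyl (3S)-2-acetyl-6-methyl-3-(2-oxoethyl)hept-5-enoate (both C2 epimers) | O=CC[C@H](CC=C(C)C)C(C(C)=O)C(=O)OC(C)(C)C
F2 | step 4 | (3S)-3-(3-methylbut-2-en-1-yl)-5-oxohexanal | O=CC[C@H](CC=C(C)C)CC(C)=O
F3 | step 4 | (5R)-5-(3-methylbut-2-en-1-yl)cyclohex-2-en-1-one | C1[C@H](CC=C(C)C)CC(=O)C=C1
F4 | step 4 | lithium (3R)-3-(3-methylbut-2-en-1-yl)cyclohexa-1,5-dien-1-olate | C1[C@H](CC=C(C)C)C=C([O-])C=C1.[Li+]
F5 | step 9 | trimethyl{[(3S,4R,5S)-4-(dimethoxymethyl)-2-methyl-3-(3-methylbut-2-en-1-yl)-5-phenylcyclohex-1-en-1-yl]oxy}silane | COC(OC)[C@H]1[C@H](CC=C(C)C)C(C)=C(O[Si](C)(C)C)C[C@@H]1c1ccccc1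
F6 | step 9 | lithium (3S,4R,5S)-4-(dimethoxymethyl)-2-methyl-3-(3-methylbut-2-en-1-yl)-5-phenylcyclohex-1-en-1-olate | COC(OC)[C@H]1[C@H](CC=C(C)C)C(C)=C([O-])C[C@@H]1c1ccccc1.[Li+]
F7 | step 13 | 2-bromo-3-hydroxy-4,5-dimethoxybenzaldehyde | COc1cc(C=O)c(Br)c(O)c1OC
F8 | step 13 | 2-bromo-3-hydroxy-4,5-dimethoxyphenyl formate | COc1cc(OC=O)c(Br)c(O)c1OC
F9 | step 13 | 2-bromo-4,5-dimethoxybenzene-1,3-diol | COc1cc(O)c(Br)c(O)c1OC
F10 | step 13 | 2-bromo-4,5-dimethoxy-1,3-bis(methoxymethoxy)benzene | COc1cc(OCOC)c(Br)c(OCOC)c1OC
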